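The ring peak of the flask cannot be read off a run: west held 0.010 M of starting material, east 0.015 M, and the flask holds 0.020 M, with feed time and [protic impurity] unchanged.

| flask | starting material | protic impurity | remark | time |
|---|---|---|---|---|
| west | 0.010 M (fed, over 1.0 h) | 0.020 M | run made earlier |  |
| east | 0.015 M (fed, over 1.0 h) | 0.020 M | run made earlier |  |
| flask | 0.020 M (fed, over 1.0 h) | 0.0200 M |  | 30 h |

- west (time / h: ring / %, starting material / %): 1.33: 13.0, 47.8; 2.00: 18.9, 27.9; 4.00: 24.7, 7.0; 6.00: 24.1, 2.1; 12.0: 20.4, 0.7; 20.0: 15.9, 0.1; 40.0: 13.5, 0
- east (time / h: ring / %, starting material / %): 1.33: 13.6, 45.5; 2.00: 18.8, 26.7; 4.00: 23.8, 6.3; 6.00: 23.4, 1.1; 12.0: 19.5, 0; 20.0: 15.4, 0.6; 40.0: 12.5, 0.3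

(standard deviation of a reading: 0.5 percentage points)

- percent here means starting material units held: one open dimer counts as two
- on the list of suspects stand: starting material -> ring; 2 starting material -> open dimer; starting material + protic impurity -> quenched substrate; ring <-> isomer of the product

- time, not beyond 30 h, at which the flask holds most ring
- the amount of ring, in percent of the starting material charged, at that time

The readings nearest the peak stand at 4.00 h, and from west to east they drop by 0.9 percentage points. This is the charge penalty, the ring lost per step of 5.00 mM in charge. It is thin against a scatter of 0.5 points per reading, but the readings at 6.00 h drop by 0.7 points. The flask lies one equal step above east, so my own reckoning gives 22.9 % at that reading time; it gives no peak time.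

The forecast puts 23 % (21.8 % to 24 %) at 4.5 h (3.7 h to 5.4 h): “Extrapolating to 0.020 M gives about 25.5% formed and a peak near 23%”.

The flask peaks at 4.63 h with 22.7 % of ring. Starting material, the limiting reagent, stands at 0 % by 30.0 h, while protic impurity keeps 55 % of its own charge. For the reckoning from the east reading at 4.00 h to fall below the forecast's low end, the step would have had to cost more than 2 points rather than 0.9 points.

    starting material → ring (k = 7.00 × 10⁻⁵ s⁻¹)
    2 starting material → open dimer (k = 0.00490 L mol⁻¹ s⁻¹)
    starting material + protic impurity → quenched substrate (k = 0.00730 L mol⁻¹ s⁻¹)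
    ring ⇌ isomer of the product (K = 1.20, k = 1.60 × 10⁻⁵ s⁻¹)

A neighbouring flask with 0.0050 M of starting material lies one step below west, so the penalty, added to the west reading at 4.00 h, gives 25.6 %. The computed peak of that neighbouring flask is 25.5 %, lower.

Readings and results were computed for an exercise.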